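**Plan**

- Retrosynthesis: cut the two caffeoyl ester C–O bonds at O1 and O3, then the ring bond C1–C6, then the chain bonds C1–C2 (dithiane ester alkylation) and C5–C6 (bromomethyl addition to an amide).
- Enabling feature: in the cyclohexane ring, C1 is a tertiary carbinol that carries the carboxyl carbon and lies 1,3 to the C5 oxygen across C6. With C5 as a ketone, C1–C6 is the aldol retron of a C5 ketone enolate (nucleophilic at C6) and a C1 α-keto ester.
- Forward: C2–C5 come from D-erythronolactone acetonide, C1 and the carboxyl carbon from a dithiane ester, C6 as CH2Br. The only ring closure is the carbocycle, by a zinc-enolate aldol of the C6-bromo ketone onto the C1 keto ester.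
- Endgame: C5 reduction, acetonide-to-diacetal exchange, double caffeoylation of O1 and O3, deprotection.
- Stereochemistry: C3 and C4 from the lactone; C1 in the aldol, relayed by the cis-acetonide; C5 by O1-directed hydride delivery; the E alkenes come with caffeic acid.

Key step: step 7

Remark on the chemistry: positions are numbered as in quinic acid (C1 bears the carboxyl group, O3 is cis to O4, O5 is trans to O4). Read this way, the given structure carries its esters on O1 and O3. Methyl 2,2-dimethoxyacetate, propane-1,3-dithiol, 2,3-O-isopropylidene-D-erythronolactone and caffeic acid are taken as purchased. A methyl ester is carried throughout so that the methanolic acetal exchange in step 9 cannot scramble it.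

**Route**

Step 1
Reactants: 1 methyl 2,2-dimethoxyacetate; 2 propane-1,3-dithiol
Product: 3 methyl 1,3-dithiane-2-carboxylate
Conditions: BF3·OEt2, CHCl3, reflux
Reagents that add atoms: none
Why: Lewis-acid-catalysed exchange of the dimethyl acetal for the six-membered cyclic dithioacetal (transthioacetalisation) is driven by release of methanol.

Step 2
Reactants: 4 2,3-O-isopropylidene-D-erythronolactone
Product: 5 (4R,5R)-5-(hydroxymethyl)-N-methoxy-N,2,2-trimethyl-1,3-dioxolane-4-carboxamide
Conditions: MeNH(OMe)·HCl, AlMe3, CH2Cl2, 0 °C to rt; then aq. potassium sodium tartrate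
Reagents that add atoms: N,O-dimethylhydroxylamine hydrochloride, CNOC.Cl
Why: Aminolysis of the lactone by the aluminium amide formed in the flask (Weinreb amide synthesis) opens the ring at the acyl carbon, so neither stereocentre is touched, and the hydroxy amide should be carried on at once because it can relactonise.

Step 3
Reactants: 5 (4R,5R)-5-(hydroxymethyl)-N-methoxy-N,2,2-trimethyl-1,3-dioxolane-4-carboxamide
Product: 6 (4R,5S)-5-(iodomethyl)-N-methoxy-N,2,2-trimethyl-1,3-dioxolane-4-carboxamide
Conditions: PPh3, I2, imidazole, toluene/MeCN, 0 °C to rt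
Reagents that add atoms: iodine, [I][I]
Why: Appel iodination converts the primary alcohol through its alkoxyphosphonium salt into the iodide by SN2 at CH2 and leaves both stereocentres alone (the descriptor change is only a priority change).

Step 4
Reactants: 3 methyl 1,3-dithiane-2-carboxylate; 6 (4R,5S)-5-(iodomethyl)-N-methoxy-N,2,2-trimethyl-1,3-dioxolane-4-carboxamide
Product: 8 methyl 2-{[(4R,5R)-5-[methoxy(methyl)carbamoyl]-2,2-dimethyl-1,3-dioxolan-4-yl]methyl}-1,3-dithiane-2-carboxylate, via sodium 2-(methoxycarbonyl)-1,3-dithian-2-ide 7 (not isolated)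
Conditions: NaH, DMF, 0 °C; then 6, rt
Reagents that add atoms: none
Why: SN2 alkylation of the doubly stabilised dithiane ester carbanion (Corey–Seebach umpolung) at the primary iodide brings in C1 and the carboxyl carbon as a masked α-keto ester, and this soft, weakly basic nucleophile should not epimerise the carbon next to the amide.

Step 5
Reactants: 8 methyl 2-{[(4R,5R)-5-[methoxy(methyl)carbamoyl]-2,2-dimethyl-1,3-dioxolan-4-yl]methyl}-1,3-dithiane-2-carboxylate
Product: 9 methyl 2-{[(4R,5R)-5-(bromoacetyl)-2,2-dimethyl-1,3-dioxolan-4-yl]methyl}-1,3-dithiane-2-carboxylate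
Conditions: CH2Br2, MeLi·LiBr, THF, −78 °C; then AcOH, −78 °C
Reagents that add atoms: dibromomethane, BrCBr
Why: Bromomethyllithium, made in the flask by bromine–lithium exchange, adds once to the Weinreb amide to give a chelated tetrahedral adduct that releases the bromomethyl ketone only on the cold acid quench (carbenoid homologation of a Weinreb amide), while the ester on the fully substituted dithiane carbon is expected to be too hindered to compete.

Step 6
Reactants: 9 methyl 2-{[(4R,5R)-5-(bromoacetyl)-2,2-dimethyl-1,3-dioxolan-4-yl]methyl}-1,3-dithiane-2-carboxylate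
Product: 10 methyl 3-[(4R,5R)-5-(bromoacetyl)-2,2-dimethyl-1,3-dioxolan-4-yl]-2-oxopropanoate
Conditions: NBS, 2,6-lutidine, acetone/H2O (9:1), −20 °C
Reagents that add atoms: water, O
Why: Oxidative hydrolysis of the dithioacetal with N-bromosuccinimide in buffered aqueous acetone (dithiane unmasking) frees the C1 ketone without strong base, so the acidic C2 methylene should not be enolised and the acetonide and the bromo ketone should survive.

Step 7
Reactants: 10 methyl 3-[(4R,5R)-5-(bromoacetyl)-2,2-dimethyl-1,3-dioxolan-4-yl]-2-oxopropanoate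
Product: 12 methyl 3,4-O-isopropylidene-5-dehydroquinate, via bromozinc enolate of the bromo ketone 11 (not isolated)
Conditions: Zn dust (activated with BrCH2CH2Br), THF, 0 °C to rt, slow addition of 10, high dilution; then H2O
Reagents that add atoms: none
Why: Proposed new method: zerovalent zinc inserts into the C6–Br bond of 10 to give the bromozinc enolate 11 of the C5 ketone, whose C6 terminus adds to the adjacent, strongly electrophilic C1 keto carbonyl, forming C1–C6 and closing the cyclohexane ring in the 6-(enolendo)-exo-trig mode to a zinc aldolate that water protonates. The closest known reactions are intramolecular Reformatsky-type aldol cyclisations of α-halo ketones onto aldehydes or ketones and Reformatsky additions to α-keto esters; their combination on an open-chain 3-deoxy-2,6-diulosonate is not known. Because the enolate arises by reduction of the C–Br bond and not by deprotonation, the more acidic C2 methylene is never enolised, so E1cB loss of the C3 oxygen and epimerisation at C4 are avoided; the bromine at C6 secures this site selectivity. The new stereocentre C1 is controlled by the cis-fused acetonide: zinc on the enolate oxygen is chelated by O4, which holds the C4–O4 bond in the enolate plane and selects the chair-like transition state with O3 pseudo-axial, and in that chair the methoxycarbonyl group must be pseudo-equatorial to escape a 1,3-diaxial contact with O3, so the alkoxide oxygen ends axial and cis to O3 and O4 (natural C1). The aldolate of this activated ketone can revert, and the natural epimer is also the one in which the zinc alkoxide is chelated by O3 and the ester carbonyl, so equilibration should work in the same direction. Addition to the C1 ketone and not to the ester carbonyl follows from six- against seven-membered closure, and high dilution with slow addition suppresses intermolecular aldol and Wurtz-type coupling.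

Step 8
Reactants: 12 methyl 3,4-O-isopropylidene-5-dehydroquinate
Product: 13 methyl 3,4-O-isopropylidenequinate
Conditions: Me4NBH(OAc)3, MeCN/AcOH (1:1), −25 °C
Reagents that add atoms: none
Why: Hydroxyl-directed reduction (Evans–Saksena type): the axial tertiary hydroxyl at C1 exchanges onto boron and delivers hydride to the face of the C5 carbonyl on which it sits, so the new C5 hydroxyl should be 1,3-anti to O1 and trans to O4, the equatorial alcohol of quinic acid.

Step 9
Reactants: 13 methyl 3,4-O-isopropylidenequinate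
Product: 14 methyl 4,5-O-[(2S,3S)-2,3-dimethoxybutane-2,3-diyl]quinate
Conditions: butane-2,3-dione, HC(OMe)3, camphorsulfonic acid (cat.), MeOH, reflux
Reagents that add atoms: butane-2,3-dione, CC(=O)C(C)=O; trimethyl orthoformate, COC(OC)OC
Why: Acid-catalysed acetal exchange in methanol removes the cis-3,4-acetonide and captures the trans-diequatorial 4,5-diol as the butane-2,3-diacetal, the thermodynamically preferred trans-fused dioxane with both methoxy groups axial (which fixes the two acetal centres), leaving exactly the O1 and O3 hydroxyls free.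

Step 10
Reactants: 15 caffeic acid
Product: 16 (E)-3-(3,4-diacetoxyphenyl)prop-2-enoic acid
Conditions: Ac2O, pyridine, rt
Reagents that add atoms: acetic anhydride, CC(=O)OC(C)=O
Why: Acetylation of both phenols (nucleophilic catalysis by pyridine) masks the catechol for the acid chloride chemistry.

Step 11
Reactants: 16 (E)-3-(3,4-diacetoxyphenyl)prop-2-enoic acid
Product: 17 (E)-3-(3,4-diacetoxyphenyl)prop-2-enoyl chloride
Conditions: (COCl)2, DMF (cat.), CH2Cl2, 0 °C to rt
Reagents that add atoms: oxalyl chloride, O=C(Cl)C(=O)Cl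
Why: Vilsmeier-type activation with oxalyl chloride and catalytic DMF gives the acid chloride without affecting the aryl acetates or the E double bond.

Step 12
Reactants: 14 methyl 4,5-O-[(2S,3S)-2,3-dimethoxybutane-2,3-diyl]quinate; 17 (E)-3-(3,4-diacetoxyphenyl)prop-2-enoyl chloride
Product: 18 methyl 1,3-bis-O-[(E)-3,4-diacetoxycinnamoyl]-4,5-O-[(2S,3S)-2,3-dimethoxybutane-2,3-diyl]quinate
Conditions: 17 (3 equiv), DMAP, pyridine, CH2Cl2, rt to 40 °C
Reagents that add atoms: none
Why: DMAP-catalysed acylation through the acylpyridinium salt should esterify the axial secondary hydroxyl at O3 and, with excess reagent and time, the tertiary hydroxyl at O1, the only two free hydroxyls, with no change at any stereocentre.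

Step 13
Reactants: 18 methyl 1,3-bis-O-[(E)-3,4-diacetoxycinnamoyl]-4,5-O-[(2S,3S)-2,3-dimethoxybutane-2,3-diyl]quinate
Product: 19 1,3-bis-O-[(E)-3,4-diacetoxycinnamoyl]-4,5-O-[(2S,3S)-2,3-dimethoxybutane-2,3-diyl]quinic acid
Conditions: LiI, EtOAc, reflux; then 1 M HCl
Reagents that add atoms: none
Why: Iodide dealkylates the methyl ester by SN2 at the methyl carbon with lithium assistance, which frees the carboxyl group without acyl–oxygen cleavage and so should leave the two cinnamate esters, the aryl acetates and the diacetal in place.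

Step 14
Reactants: 19 1,3-bis-O-[(E)-3,4-diacetoxycinnamoyl]-4,5-O-[(2S,3S)-2,3-dimethoxybutane-2,3-diyl]quinic acid
Product: 20 1,3-di-O-caffeoylquinic acid
Conditions: 2 M aq. HCl/THF (1:4), rt
Reagents that add atoms: none
Why: Aqueous acid hydrolyses the butane-2,3-diacetal and the four aryl acetates (acetal and phenyl ester hydrolysis) much faster than the hindered, conjugated cinnamate esters, and acyl migration between O3 and O4 is slow at low pH, so the 1,3-diester pattern and the four ring stereocentres should be kept.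

**Compound list**

1 | methyl 2,2-dimethoxyacetate | COC(OC)C(=O)OC | starting material
2 | propane-1,3-dithiol | SCCCS | starting material
3 | methyl 1,3-dithiane-2-carboxylate | COC(=O)C1SCCCS1 | intermediate
4 | 2,3-O-isopropylidene-D-erythronolactone, (3aR,6aR)-2,2-dimethyldihydrofuro[3,4-d][1,3]dioxol-4(3aH)-one | O=C1OC[C@H]2OC(C)(C)O[C@@H]12 | starting material
5 | (4R,5R)-5-(hydroxymethyl)-N-methoxy-N,2,2-trimethyl-1,3-dioxolane-4-carboxamide | OC[C@H]1OC(C)(C)O[C@H]1C(=O)N(C)OC | intermediate
6 | (4R,5S)-5-(iodomethyl)-N-methoxy-N,2,2-trimethyl-1,3-dioxolane-4-carboxamide | IC[C@H]1OC(C)(C)O[C@H]1C(=O)N(C)OC | intermediate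
7 | sodium 2-(methoxycarbonyl)-1,3-dithian-2-ide (sodium salt of 3) | [Na+].COC(=O)[C-]1SCCCS1 | intermediate (not isolated)
8 | methyl 2-{[(4R,5R)-5-[methoxy(methyl)carbamoyl]-2,2-dimethyl-1,3-dioxolan-4-yl]methyl}-1,3-dithiane-2-carboxylate | COC(=O)C1(C[C@H]2OC(C)(C)O[C@H]2C(=O)N(C)OC)SCCCS1 | intermediate
9 | methyl 2-{[(4R,5R)-5-(bromoacetyl)-2,2-dimethyl-1,3-dioxolan-4-yl]methyl}-1,3-dithiane-2-carboxylate | COC(=O)C1(C[C@H]2OC(C)(C)O[C@H]2C(=O)CBr)SCCCS1 | intermediate
10 | methyl 3-[(4R,5R)-5-(bromoacetyl)-2,2-dimethyl-1,3-dioxolan-4-yl]-2-oxopropanoate (key-step precursor) | COC(=O)C(=O)C[C@H]1OC(C)(C)O[C@H]1C(=O)CBr | intermediate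
11 | bromozinc enolate of 10 (zinc on the C5 enolate oxygen, C5=C6 methylene) | COC(=O)C(=O)C[C@H]1OC(C)(C)O[C@H]1C(=C)O[Zn]Br | intermediate (not isolated)
12 | methyl 3,4-O-isopropylidene-5-dehydroquinate, methyl (1S,3R,4R)-1-hydroxy-3,4-(isopropylidenedioxy)-5-oxocyclohexane-1-carboxylate (key-step product) | CC1(C)O[C@@H]2C[C@@](O)(C(=O)OC)CC(=O)[C@@H]2O1 | intermediate
13 | methyl 3,4-O-isopropylidenequinate (O1–H and O5–H free) | CC1(C)O[C@@H]2C[C@@](O)(C(=O)OC)C[C@@H](O)[C@@H]2O1 | intermediate
14 | methyl 4,5-O-[(2S,3S)-2,3-dimethoxybutane-2,3-diyl]quinate (O1–H and O3–H free) | COC(=O)[C@]1(O)C[C@@H](O)[C@H]2O[C@](C)(OC)[C@@](C)(OC)O[C@@H]2C1 | intermediate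
15 | caffeic acid, (E)-3-(3,4-dihydroxyphenyl)prop-2-enoic acid | OC(=O)/C=C/c1ccc(O)c(O)c1 | starting material
16 | (E)-3-(3,4-diacetoxyphenyl)prop-2-enoic acid | CC(=O)Oc1ccc(/C=C/C(=O)O)cc1OC(C)=O | intermediate
17 | (E)-3-(3,4-diacetoxyphenyl)prop-2-enoyl chloride | CC(=O)Oc1ccc(/C=C/C(=O)Cl)cc1OC(C)=O | intermediate
18 | methyl 1,3-bis-O-[(E)-3,4-diacetoxycinnamoyl]-4,5-O-[(2S,3S)-2,3-dimethoxybutane-2,3-diyl]quinate | COC(=O)[C@]1(OC(=O)/C=C/c3ccc(OC(C)=O)c(OC(C)=O)c3)C[C@@H](OC(=O)/C=C/c4ccc(OC(C)=O)c(OC(C)=O)c4)[C@H]2O[C@](C)(OC)[C@@](C)(OC)O[C@@H]2C1 | intermediate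
19 | 1,3-bis-O-[(E)-3,4-diacetoxycinnamoyl]-4,5-O-[(2S,3S)-2,3-dimethoxybutane-2,3-diyl]quinic acid | OC(=O)[C@]1(OC(=O)/C=C/c3ccc(OC(C)=O)c(OC(C)=O)c3)C[C@@H](OC(=O)/C=C/c4ccc(OC(C)=O)c(OC(C)=O)c4)[C@H]2O[C@](C)(OC)[C@@](C)(OC)O[C@@H]2C1 | intermediate
20 | 1,3-di-O-caffeoylquinic acid | O=C(/C=C/c1ccc(O)c(O)c1)O[C@@H]1C[C@@](OC(=O)/C=C/c2ccc(O)c(O)c2)(C(=O)O)C[C@@H](O)[C@@H]1O | target

**Step count and risks**

Total step count: 14. Longest linear sequence: 11 steps (4 to 20 through steps 2–9 and 12–14).

Steps most likely to fail: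

1. Step 7 (proposed new method). The zinc enolate may be protonated (simple debromination), may take a proton from C2 with β-elimination of O3 to follow, may react between molecules, or may add with poor facial selectivity at C1.
   Fallback with known reaction types, setting out from 8 and returning at 12: MeMgBr (THF, −20 °C) converts the Weinreb amide 8 into the methyl ketone methyl 2-{[(4R,5R)-5-acetyl-2,2-dimethyl-1,3-dioxolan-4-yl]methyl}-1,3-dithiane-2-carboxylate F1. Wittig methylenation (Ph3PCH3Br, KN(SiMe3)2, THF, −78 to 0 °C) gives methyl 2-{[(4R,5S)-2,2-dimethyl-5-(prop-1-en-2-yl)-1,3-dioxolan-4-yl]methyl}-1,3-dithiane-2-carboxylate F2. Dithioacetal hydrolysis with PhI(OCOCF3)2 in aqueous MeCN, which spares the alkene, gives methyl 3-[(4R,5S)-2,2-dimethyl-5-(prop-1-en-2-yl)-1,3-dioxolan-4-yl]-2-oxopropanoate F3. A Lewis-acid-catalysed intramolecular carbonyl-ene reaction (Sc(OTf)3, CH2Cl2) joins the alkene terminus to the keto carbonyl, forming the same C1–C6 bond without any enolate, to give methyl 5-deoxy-3,4-O-isopropylidene-5-methylidenequinate F4. Ozonolysis of the exocyclic methylene (O3, CH2Cl2/MeOH, −78 °C, then Me2S) gives 12.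

2. Step 4. Displacement at the β-oxygenated primary carbon may be slow and be overtaken by intramolecular O-alkylation by the amide carbonyl (ending as lactone 4 on work-up) or by elimination.
   Fallback setting out from 5 and returning at 10, forming C1–C2 by olefination instead of SN2: Dess–Martin oxidation of 5 (NaHCO3, CH2Cl2) gives (4R,5S)-5-formyl-N-methoxy-N,2,2-trimethyl-1,3-dioxolane-4-carboxamide F5. Horner–Wadsworth–Emmons reaction with methyl 2-(tert-butyldimethylsilyloxy)-2-(dimethoxyphosphoryl)acetate (LiN(SiMe3)2, THF, −78 °C) gives the silyl enol ether of the keto ester, methyl 2-(tert-butyldimethylsilyloxy)-3-{(4R,5R)-5-[methoxy(methyl)carbamoyl]-2,2-dimethyl-1,3-dioxolan-4-yl}prop-2-enoate F6 (either alkene isomer serves). Bromomethyllithium under the conditions of step 5 gives methyl 3-[(4R,5R)-5-(bromoacetyl)-2,2-dimethyl-1,3-dioxolan-4-yl]-2-(tert-butyldimethylsilyloxy)prop-2-enoate F7. HF·pyridine (THF, 0 °C) cleaves the silyl enol ether to 10.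

3. Step 12. Acylation of the hindered tertiary O1 hydroxyl, syn-axial to the newly formed O3 ester, may stall at the 3-monoester.
   Fallback setting out from 13 and returning at 20, with the two esters introduced one after the other on the 1,5-lactone: heating 13 with TsOH (cat.) in toluene with removal of methanol closes the lactone to 3,4-O-isopropylidene-1,5-quinide F8, whose only free hydroxyl is O1–H. Acylation with 17 (DMAP, pyridine) gives 1-O-[(E)-3,4-diacetoxycinnamoyl]-3,4-O-isopropylidene-1,5-quinide F9. Aqueous TFA in CH2Cl2 at 0 °C removes the acetonide to give 1-O-[(E)-3,4-diacetoxycinnamoyl]-1,5-quinide F10. One equivalent of 17 (pyridine, CH2Cl2, −20 °C) should acylate the equatorial O3–H of the lactone in preference to the axial O4–H, giving 1,3-bis-O-[(E)-3,4-diacetoxycinnamoyl]-1,5-quinide F11. 2 M aq. HCl/THF then hydrolyses the four aryl acetates and the lactone to 20.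

Further compounds
F1 | step 7 | methyl 2-{[(4R,5R)-5-acetyl-2,2-dimethyl-1,3-dioxolan-4-yl]methyl}-1,3-dithiane-2-carboxylate | COC(=O)C1(C[C@H]2OC(C)(C)O[C@H]2C(C)=O)SCCCS1
F2 | step 7 | methyl 2-{[(4R,5S)-2,2-dimethyl-5-(prop-1-en-2-yl)-1,3-dioxolan-4-yl]methyl}-1,3-dithiane-2-carboxylate | COC(=O)C1(C[C@H]2OC(C)(C)O[C@H]2C(C)=C)SCCCS1
F3 | step 7 | methyl 3-[(4R,5S)-2,2-dimethyl-5-(prop-1-en-2-yl)-1,3-dioxolan-4-yl]-2-oxopropanoate | COC(=O)C(=O)C[C@H]1OC(C)(C)O[C@H]1C(C)=C
F4 | step 7 | methyl 5-deoxy-3,4-O-isopropylidene-5-methylidenequinate | CC1(C)O[C@@H]2C[C@@](O)(C(=O)OC)CC(=C)[C@@H]2O1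
F5 | step 4 | (4R,5S)-5-formyl-N-methoxy-N,2,2-trimethyl-1,3-dioxolane-4-carboxamide | O=C[C@H]1OC(C)(C)O[C@H]1C(=O)N(C)OC
F6 | step 4 | methyl 2-(tert-butyldimethylsilyloxy)-3-{(4R,5R)-5-[methoxy(methyl)carbamoyl]-2,2-dimethyl-1,3-dioxolan-4-yl}prop-2-enoate (alkene geometry not fixed) | COC(=O)C(O[Si](C)(C)C(C)(C)C)=C[C@H]1OC(C)(C)O[C@H]1C(=O)N(C)OC
F7 | step 4 | methyl 3-[(4R,5R)-5-(bromoacetyl)-2,2-dimethyl-1,3-dioxolan-4-yl]-2-(tert-butyldimethylsilyloxy)prop-2-enoate (alkene geometry not fixed) | COC(=O)C(O[Si](C)(C)C(C)(C)C)=C[C@H]1OC(C)(C)O[C@H]1C(=O)CBr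
F8 | step 12 | 3,4-O-isopropylidene-1,5-quinide | CC1(C)O[C@@H]2C[C@]3(O)C[C@@H](OC3=O)[C@@H]2O1
F9 | step 12 | 1-O-[(E)-3,4-diacetoxycinnamoyl]-3,4-O-isopropylidene-1,5-quinide | CC1(C)O[C@@H]2C[C@]3(OC(=O)/C=C/c4ccc(OC(C)=O)c(OC(C)=O)c4)C[C@@H](OC3=O)[C@@H]2O1
F10 | step 12 | 1-O-[(E)-3,4-diacetoxycinnamoyl]-1,5-quinide | O[C@@H]1C[C@]2(OC(=O)/C=C/c3ccc(OC(C)=O)c(OC(C)=O)c3)C[C@@H](OC2=O)[C@@H]1O
F11 | step 12 | 1,3-bis-O-[(E)-3,4-diacetoxycinnamoyl]-1,5-quinide | O=C(/C=C/c1ccc(OC(C)=O)c(OC(C)=O)c1)O[C@@H]1C[C@]2(OC(=O)/C=C/c3ccc(OC(C)=O)c(OC(C)=O)c3)C[C@@H](OC2=O)[C@@H]1O
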